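## The problem

The target is a flavone (rings A and C fused, ring B the 2-phenyl group) whose ring A carries an N-methylpiperidine at C6, joined through C2′. C6 sits between the methoxy-bearing C5 and the hydroxy-bearing C7, and para to C8a, the carbon bonded to the ring oxygen O1. The only stereocentre is C2′ (S), and nothing else in the molecule can relay chirality to it, so it must be set absolutely by an auxiliary or reagent and then carried unchanged. That centre is benzylic to a ring with oxygen donors ortho, ortho and para to it and is α to nitrogen. The C2′–N bond can therefore ionize reversibly, under strong acid when nitrogen is acylated, or under base and heat when a free ortho or para phenol faces a basic nitrogen, and either event erases the configuration. The oxygen pattern is the awkward one: the methyl group sits on the chelated peri oxygen O5 and the free hydroxyl on O7, the reverse of what direct alkylation or Lewis-acid dealkylation of a 5,7-dioxygenated flavone gives. The pyranone is a Michael acceptor and would not survive an organomagnesium reagent, and a tertiary N-methyl amine would be quaternized by any methylating agent used on a phenol. The enabling feature is that C2′ is an aldehyde-level carbon on C6, that N1′ and C3′–C6′ form one unbranched chain, and that a 4-oxy-2,6-dimethoxyphenyl group is symmetric about the C6–C8a axis. A sulfinimine of a symmetric benzaldehyde can thus take up a four-carbon nucleophile and close the ring on nitrogen, while the choice of which ortho carbon becomes C4a is left to a stage where both are identical.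

## Retrosynthesis

**N–CH3 and the last protecting groups (20 from 19).** The N-methyl bond is cut last, together with the O7-benzyl and N-benzyloxycarbonyl groups of 19. This is preferred to carrying the methyl group earlier, because a basic tertiary amine cannot coexist with the O-methylation that precedes this step. Formaldehyde supplies the carbon, and the hydrogen that removes both benzyl-type groups also reduces the iminium ion. The forward step must not saturate C2=C3 or cleave the ring C2′–N bond.

**O5–CH3 and O7–benzyl (19 from 17 through 18).** Both alkyl–oxygen bonds are cut back to the diphenol 17. The two hydroxyls differ enough in acidity to be alkylated in sequence: O7–H is free and para to the acyl-bearing carbon, O5–H is chelated to the C4 carbonyl. With nitrogen as a carbamate there is no third nucleophile. The forward reaction must benzylate O7 before any methylating agent is present.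

**N–CO and the two O–CH3 bonds of ring A (17 from 15 through 16).** The methyl ethers that kept the arene symmetric are cleaved only once the flavone exists, since Lewis-acid cleavage alone would free O5 first and give the wrong isomer. Both are therefore removed and the oxygens re-differentiated. The amino diphenol 16 is the form most able to lose configuration, so it is acylated in the same operation rather than stored.

**C4–C4a (15 from 13 through 14).** The pyranone is opened at the aryl–carbonyl bond to a 3-aryloxy-3-phenylacrylic acid. The two carbons ortho to the ether oxygen are equivalent, so only one chromone can form. A stepwise acetophenone-based flavone synthesis would take more steps and would also need an aromatic acylation. The sulfinyl group is taken off by HCl just before the acylation, so that nitrogen is a protonated amine during the strongly acidic step, the state in which C2′–N is least likely to ionize.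

**O1–C2 (13 from 12, and 12 from 10 and 11).** The aryl vinyl ether is cut to phenol 10 and ethyl phenylpropiolate 11, followed by ester hydrolysis. Forming the O–C bond first under base fixes the flavone connectivity. An acid-mediated one-flask union of a phenol with a propiolic acid could instead give a 4-phenylcoumarin by hydroarylation. The fully substituted sulfinamide nitrogen of 10 cannot compete as a nucleophile, which a free secondary amine would.

**O–benzyl (10 from 9).** The para oxygen must be masked during imine formation and Grignard addition, because a para phenoxide would quench the reagent and deactivate the imine. Hydrogenolysis removes the benzyl group under neutral conditions that leave the sulfinamide in place.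

**C2′–C3′ and N–C6′ (9 from 5 and 7 through 8).** The piperidine is cut at these two bonds, which reduces it to an aldehyde carbon, a sulfinamide nitrogen and a four-carbon chain with a metal at one end and chloride at the other. Cutting C6–C2′ instead would need a di-ortho-substituted aryl nucleophile and a separate source of asymmetry. Cutting N–C2′ alone would need asymmetric reduction of a hindered cyclic imine. The chosen cut lets the sulfur stereocentre of 5 set C2′ in the addition, and the same nitrogen then closes the ring. The forward reaction must add to a hindered, donor-rich imine with face selectivity and then N-alkylate in the same flask.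

**C=N, O–benzyl and C–Mg (5 from 3 and 4; 3 from 1 and 2; 7 from 6).** The sulfinimine comes from condensation of aldehyde 3 with (R)-sulfinamide 4. Aldehyde 3 comes from benzylation of the commercial phenol 1 with 2. Reagent 7 comes from magnesium insertion into the C–Br bond of 6. All three are routine, and the starting materials are simple and commercial.

## Roads not taken

**Alternative 1:** The cut is made on the finished flavone at N–C2′ and C2′–C3′, leaving 7-hydroxy-5-methoxy-4-oxo-2-phenyl-4H-chromene-6-carbaldehyde (A1) and (3Z)-4-(trimethylsilyl)but-3-en-1-amine (A2). Forward, A1 and A2 condense to an iminium ion, the silicon-bearing alkene carbon attacks the iminium carbon, and loss of silicon gives 7-hydroxy-5-methoxy-2-phenyl-6-[(2S)-1,2,5,6-tetrahydropyridin-2-yl]-4H-chromen-4-one (A3). Alkene hydrogenation and N-methylation would finish.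
- Merits: the step is convergent and forms two bonds and the ring at once. A1 already carries the 5-methoxy-7-hydroxy pattern, so the late oxygen differentiation of the chosen plan disappears. After the heterocycle is made, this road is clearly shorter.
- Weak points: the iminium ion is planar and neither A1 nor A2 is chiral, so A3 would be racemic unless an asymmetric variant were developed for a substrate class where none is established. The carbonyl of A1 is a vinylogous acid hydrogen-bonded to the 7-hydroxyl, which makes a poor electrophile for a weak π-nucleophile. A1 itself needs a C6-selective formylation where C8 normally competes. A3 is an allylic, benzylic amine beside a free phenol, and its ring alkene must be hydrogenated next to C2=C3 and a hydrogenolysable C–N bond.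
- Comparison: the chosen plan has a longer endgame, but it offers an auxiliary with a predictable sense of induction and a ring construction done before the pyranone exists.

**Alternative 2:** Ring A is cut at C5–C6 and C7–C8 (C4a–C5 is broken and re-formed on the way). The precursors are 3-[(4-methoxyphenyl)methoxy]cyclobut-2-en-1-one (A4) and tert-butyl (2S)-2-({[tri(propan-2-yl)silyl]oxy}ethynyl)piperidine-1-carboxylate (A5). Forward, a Danheiser benzannulation: heating opens A4 to a vinylketene, which adds to A5; 4π opening and 6π closure then give tert-butyl (2S)-2-{2-hydroxy-4-[(4-methoxyphenyl)methoxy]-6-[tri(propan-2-yl)silyloxy]phenyl}piperidine-1-carboxylate (A6).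
- Merits: the stereocentre comes from the chiral pool, not from induction. The three oxygens arrive differentiated (free hydroxyl at the future C5, silyl ether at C7, a benzyl-type ether at the future O1). This is exactly the distinction that costs the chosen plan steps 9 and 10, and here this road is better.
- Weak points: A5 must be made from an α-amino ester through an ynolate under strongly basic conditions next to the stereocentre. It is a branched, hindered partner for the cycloaddition, and the thermal cascade must tolerate a carbamate and a silyl ynol ether. Ring A of A6 is no longer symmetric, so closing the pyranone at the future C4a and not at C8 becomes a selectivity question decided only by the bulk of the silyl ether. Nitrogen is a carbamate on the most electron-rich form of the ring, the arrangement in which acid opens C2′–N.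
- Comparison: the chosen plan offers a commercial arene, an annulation whose regiochemistry is fixed by symmetry, and a well-precedented way of making the piperidine.

**Alternative 3:** The strategic bond is C4–C4a on a symmetric phenol ether. The carboxyl of 3-{3,5-dimethoxy-4-[(2S)-1-methylpiperidin-2-yl]phenoxy}-3-phenylprop-2-enoic acid (A7) acylates a ring carbon ortho to the ether oxygen and gives 5,7-dimethoxy-6-[(2S)-1-methylpiperidin-2-yl]-2-phenyl-4H-chromen-4-one (A8).
- Merits: symmetry decides the regiochemistry. The nitrogen is already methylated and basic, so it is protonated and robust during the acylation. The flavone emerges with its final N-substituent, which saves a carbamate on and off.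
- Weak points: as a strategy it leaves open how C2′ is set, so A7 still needs an asymmetric piperidine synthesis. From A8 both methyl ethers must be cleaved and O5 re-methylated in the presence of a nucleophilic N-methyl amine, where a methylating agent would quaternize nitrogen.
- Comparison: the chosen plan uses the same ring closure as a supporting step (step 8) on the N-unsubstituted acid and moves N-methylation to the last step. Its cost is the carbamate detour.

Key step: step 4

Assumption: the magnesium-chelated chair model for Grignard additions to N-tert-butanesulfinyl aldimines is taken to hold for this di-ortho-methoxy aldimine, so the (R)-sulfinamide is chosen to give the (S)-configured carbon.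

## Route

Step 1
Reactants: 1 4-hydroxy-2,6-dimethoxybenzaldehyde; 2 benzyl bromide
Product: 3 4-(benzyloxy)-2,6-dimethoxybenzaldehyde
Conditions: K2CO3, DMF, 23 °C
Reagents that add atoms: none
Why: Williamson ether synthesis on the only hydroxyl; the benzyl ether prevents a para phenoxide that would quench the Grignard reagent and deactivate the imine.

Step 2
Reactants: 3 4-(benzyloxy)-2,6-dimethoxybenzaldehyde; 4 (R)-2-methylpropane-2-sulfinamide
Product: 5 (R)-N-[(E)-[4-(benzyloxy)-2,6-dimethoxyphenyl]methylidene]-2-methylpropane-2-sulfinamide
Conditions: Ti(OEt)4, THF, 65 °C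
Reagents that add atoms: none
Why: Ti(OEt)4-mediated condensation of an aldehyde with tert-butanesulfinamide; the titanium alkoxide activates the hindered, donor-rich carbonyl and takes up the water, and the aldimine should form as the (E) isomer only.

Step 3
Reactants: 6 1-bromo-4-chlorobutane
Product: 7 4-chlorobutylmagnesium bromide (solution in Et2O, used at once)
Conditions: Mg turnings, cat. I2, Et2O, 0 → 25 °C
Reagents that add atoms: magnesium, [Mg]
Why: Grignard formation; magnesium inserts into the C–Br bond much faster than into the C–Cl bond, and keeping the solution at or below 25 °C should hold Wurtz coupling and self-alkylation to a minor level.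

Step 4
Reactants: 5 (R)-N-[(E)-[4-(benzyloxy)-2,6-dimethoxyphenyl]methylidene]-2-methylpropane-2-sulfinamide; 7 4-chlorobutylmagnesium bromide
Product: 9 (2S)-2-[4-(benzyloxy)-2,6-dimethoxyphenyl]-1-[(R)-2-methylpropane-2-sulfinyl]piperidine, via open-chain chloroalkyl sulfinamide salt 8 (not isolated)
Conditions: 7 (2 equiv, Et2O), toluene, −78 → −40 °C; then KN(SiMe3)2, THF, −40 → 23 °C; aq. NH4Cl
Reagents that add atoms: none
Why: Reagent 7 should add to the C=N bond of 5 through a magnesium-bridged six-membered chair in which the metal is held by the sulfinyl oxygen and both the tert-butyl group and the aryl group of the (E)-imine are equatorial, so the alkyl group reaches the face that gives the (S) carbon of 8 (priorities N > aryl > alkyl). KN(SiMe3)2 and THF then turn the magnesium sulfinamide into the more nucleophilic potassium salt, whose nitrogen displaces the primary chloride within the molecule. The closest known reaction type is the addition of ω-haloalkyl Grignard reagents to N-tert-butanesulfinyl aldimines with base-induced cyclization to N-sulfinyl pyrrolidines and piperidines. The piperidine ring closes by 6-exo-tet SN2 N-alkylation (N–C6′) after C2′–C3′ has been formed in the addition. The one new stereocentre, C2′, is controlled by the sulfur stereocentre of the auxiliary through the chelated chair and is not touched in the ring closure. The step needs diastereofacial selectivity at C=N and selectivity of the carbon–magnesium end for the imine over the reagent's own C–Cl end. The first is secured by running the addition in toluene with only the ether that comes with the reagent and by the single (E) geometry of the aldimine; the second by the low temperature and the inertness of a primary chloride toward a Grignard reagent. The two identical ortho methoxy groups make the two rotamers of the aryl group equivalent, so only the face of the C=N bond matters.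

Step 5
Reactants: 9 (2S)-2-[4-(benzyloxy)-2,6-dimethoxyphenyl]-1-[(R)-2-methylpropane-2-sulfinyl]piperidine
Product: 10 3,5-dimethoxy-4-[(2S)-1-[(R)-2-methylpropane-2-sulfinyl]piperidin-2-yl]phenol
Conditions: H2 (1 atm), Pd/C, EtOAc–EtOH, 23 °C
Reagents that add atoms: none
Why: Hydrogenolysis of an aryl benzyl ether; the sulfinamide has no bond that is reduced under these conditions, and the ring C2′–N bond, shielded by two ortho methoxy groups and carrying a non-basic nitrogen, is not expected to cleave.

Step 6
Reactants: 10 3,5-dimethoxy-4-[(2S)-1-[(R)-2-methylpropane-2-sulfinyl]piperidin-2-yl]phenol; 11 ethyl 3-phenylprop-2-ynoate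
Product: 12 ethyl 3-{3,5-dimethoxy-4-[(2S)-1-[(R)-2-methylpropane-2-sulfinyl]piperidin-2-yl]phenoxy}-3-phenylprop-2-enoate (E/Z mixture)
Conditions: K2CO3, DMF, 60 °C
Reagents that add atoms: none
Why: Base-mediated conjugate (oxa-Michael) addition of the phenoxide to the β-carbon of the alkynoate; the hydroxyl of 10 has no ortho substituent, the nitrogen is fully substituted, and both alkene isomers are usable because they equilibrate under the acid of step 8.

Step 7
Reactants: 12 ethyl 3-{3,5-dimethoxy-4-[(2S)-1-[(R)-2-methylpropane-2-sulfinyl]piperidin-2-yl]phenoxy}-3-phenylprop-2-enoate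
Product: 13 3-{3,5-dimethoxy-4-[(2S)-1-[(R)-2-methylpropane-2-sulfinyl]piperidin-2-yl]phenoxy}-3-phenylprop-2-enoic acid
Conditions: LiOH, THF–MeOH–H2O, 23 → 40 °C; AcOH to pH 5
Reagents that add atoms: lithium hydroxide (hydroxide oxygen), [Li+].[OH-]
Why: Ester saponification; the sulfinamide is inert to hydroxide, and acidification only to pH 5 should leave the S–N bond intact.

Step 8
Reactants: 13 3-{3,5-dimethoxy-4-[(2S)-1-[(R)-2-methylpropane-2-sulfinyl]piperidin-2-yl]phenoxy}-3-phenylprop-2-enoic acid
Product: 15 5,7-dimethoxy-2-phenyl-6-[(2S)-piperidin-2-yl]-4H-chromen-4-one, via amino acid hydrochloride 14 (not isolated)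
Conditions: HCl (4 M in 1,4-dioxane), 23 °C; evaporate; then P2O5 in CH3SO3H (1:10 w/w), 23 → 40 °C; aq. Na2CO3
Reagents that add atoms: hydrogen chloride (chloride of the salt 14 only), Cl
Why: Acidolysis of the S–N bond by HCl, then intramolecular Friedel–Crafts acylation by the activated carboxyl onto a carbon ortho to the aryloxy oxygen (chromone synthesis from a 3-aryloxyacrylic acid); the two ortho carbons are equivalent so one chromone should result, the site is activated by oxygen ortho, ortho and para, and the nitrogen is a protonated amine, the state in which C2′–N is least prone to ionize.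

Step 9
Reactants: 15 5,7-dimethoxy-2-phenyl-6-[(2S)-piperidin-2-yl]-4H-chromen-4-one
Product: 17 benzyl (2S)-2-(5,7-dihydroxy-4-oxo-2-phenyl-4H-chromen-6-yl)piperidine-1-carboxylate, via amino diphenol 16 (not isolated)
Conditions: BBr3 (6 equiv), CH2Cl2, −78 → 23 °C; MeOH, evaporate; then CbzCl (1.05 equiv), NaHCO3, THF–H2O, 0 °C
Reagents that add atoms: benzyl chloroformate, O=C(Cl)OCc1ccccc1
Why: Lewis-acid cleavage of both aryl methyl ethers by BBr3 (the chelated 5-ether first, the 7-ether on warming), then Schotten–Baumann N-acylation of the crude amine, which outcompetes the phenols for the chloroformate; acylating at once means the amino diphenol, the form most able to lose configuration by reversible C2′–N cleavage, is never stored.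

Step 10
Reactants: 17 benzyl (2S)-2-(5,7-dihydroxy-4-oxo-2-phenyl-4H-chromen-6-yl)piperidine-1-carboxylate; 2 benzyl bromide
Product: 19 benzyl (2S)-2-[7-(benzyloxy)-5-methoxy-4-oxo-2-phenyl-4H-chromen-6-yl]piperidine-1-carboxylate, via 7-O-benzyl 5-hydroxy carbamate 18 (not isolated)
Conditions: 2 (1.05 equiv), K2CO3, DMF, 23 °C; then MeI (excess), 45 °C
Reagents that add atoms: iodomethane, CI
Why: Two Williamson alkylations in the order of phenol acidity: the 7-hydroxyl, para to the acyl-bearing carbon and not hydrogen-bonded, should be benzylated at room temperature, and the 5-hydroxyl, chelated to the C4 carbonyl, methylated afterwards on warming; the carbamate nitrogen has no N–H and is not nucleophilic, so it cannot be alkylated.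

Step 11
Reactants: 19 benzyl (2S)-2-[7-(benzyloxy)-5-methoxy-4-oxo-2-phenyl-4H-chromen-6-yl]piperidine-1-carboxylate
Product: 20 7-hydroxy-5-methoxy-6-[(2S)-1-methylpiperidin-2-yl]-2-phenyl-4H-chromen-4-one
Conditions: H2 (1 atm), Pd/C, aq. HCHO, MeOH–THF, 23 °C
Reagents that add atoms: formaldehyde, C=O
Why: Hydrogenolysis of the benzyl ether and the benzyl carbamate with reductive N-methylation of the freed secondary amine by formaldehyde in the same flask; the C2=C3 bond of the chromone is a vinylogous ester and should be reduced far more slowly than benzyl C–O bonds are cleaved, and C2′ takes no part.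

## Compound list

1 | 4-hydroxy-2,6-dimethoxybenzaldehyde | COc1cc(O)cc(OC)c1C=O | starting material
2 | benzyl bromide | BrCc1ccccc1 | starting material
3 | 4-(benzyloxy)-2,6-dimethoxybenzaldehyde | COc1cc(OCc2ccccc2)cc(OC)c1C=O | intermediate
4 | (R)-2-methylpropane-2-sulfinamide | CC(C)(C)[S@@](=O)N | starting material
5 | (R)-N-[(E)-[4-(benzyloxy)-2,6-dimethoxyphenyl]methylidene]-2-methylpropane-2-sulfinamide | CC(C)(C)[S@@](=O)/N=C/c1c(OC)cc(OCc2ccccc2)cc1OC | intermediate
6 | 1-bromo-4-chlorobutane | ClCCCCBr | starting material
7 | 4-chlorobutylmagnesium bromide | ClCCCC[Mg]Br | intermediate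
8 | (R)-N-{(1S)-1-[4-(benzyloxy)-2,6-dimethoxyphenyl]-5-chloropentyl}-2-methylpropane-2-sulfinamide (present as its N-metal salt) | CC(C)(C)[S@@](=O)N[C@@H](CCCCCl)c1c(OC)cc(OCc2ccccc2)cc1OC | intermediate (not isolated)
9 | (2S)-2-[4-(benzyloxy)-2,6-dimethoxyphenyl]-1-[(R)-2-methylpropane-2-sulfinyl]piperidine | CC(C)(C)[S@@](=O)N1CCCC[C@H]1c1c(OC)cc(OCc2ccccc2)cc1OC | intermediate
10 | 3,5-dimethoxy-4-[(2S)-1-[(R)-2-methylpropane-2-sulfinyl]piperidin-2-yl]phenol | CC(C)(C)[S@@](=O)N1CCCC[C@H]1c1c(OC)cc(O)cc1OC | intermediate
11 | ethyl 3-phenylprop-2-ynoate | CCOC(=O)C#Cc1ccccc1 | starting material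
12 | ethyl 3-{3,5-dimethoxy-4-[(2S)-1-[(R)-2-methylpropane-2-sulfinyl]piperidin-2-yl]phenoxy}-3-phenylprop-2-enoate (E/Z mixture) | CC(C)(C)[S@@](=O)N1CCCC[C@H]1c1c(OC)cc(OC(=CC(=O)OCC)c2ccccc2)cc1OC | intermediate
13 | 3-{3,5-dimethoxy-4-[(2S)-1-[(R)-2-methylpropane-2-sulfinyl]piperidin-2-yl]phenoxy}-3-phenylprop-2-enoic acid (E/Z mixture) | CC(C)(C)[S@@](=O)N1CCCC[C@H]1c1c(OC)cc(OC(=CC(=O)O)c2ccccc2)cc1OC | intermediate
14 | 3-{3,5-dimethoxy-4-[(2S)-piperidin-2-yl]phenoxy}-3-phenylprop-2-enoic acid hydrochloride | N1CCCC[C@H]1c1c(OC)cc(OC(=CC(=O)O)c2ccccc2)cc1OC.Cl | intermediate (not isolated)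
15 | 5,7-dimethoxy-2-phenyl-6-[(2S)-piperidin-2-yl]-4H-chromen-4-one | N1CCCC[C@H]1c1c(OC)cc2oc(-c3ccccc3)cc(=O)c2c1OC | intermediate
16 | 5,7-dihydroxy-2-phenyl-6-[(2S)-piperidin-2-yl]-4H-chromen-4-one (carried crude as its hydrobromide) | N1CCCC[C@H]1c1c(O)cc2oc(-c3ccccc3)cc(=O)c2c1O | intermediate (not isolated)
17 | benzyl (2S)-2-(5,7-dihydroxy-4-oxo-2-phenyl-4H-chromen-6-yl)piperidine-1-carboxylate | O=C(OCc1ccccc1)N1CCCC[C@H]1c1c(O)cc2oc(-c3ccccc3)cc(=O)c2c1O | intermediate
18 | benzyl (2S)-2-[7-(benzyloxy)-5-hydroxy-4-oxo-2-phenyl-4H-chromen-6-yl]piperidine-1-carboxylate | O=C(OCc1ccccc1)N1CCCC[C@H]1c1c(OCc2ccccc2)cc2oc(-c3ccccc3)cc(=O)c2c1O | intermediate (not isolated)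
19 | benzyl (2S)-2-[7-(benzyloxy)-5-methoxy-4-oxo-2-phenyl-4H-chromen-6-yl]piperidine-1-carboxylate | O=C(OCc1ccccc1)N1CCCC[C@H]1c1c(OCc2ccccc2)cc2oc(-c3ccccc3)cc(=O)c2c1OC | intermediate
20 | 7-hydroxy-5-methoxy-6-[(2S)-1-methylpiperidin-2-yl]-2-phenyl-4H-chromen-4-one | CN1CCCC[C@H]1c1c(O)cc2oc(-c3ccccc3)cc(=O)c2c1OC | target

## Step count and least certain steps

Total steps: 11. Longest linear sequence: 10 (steps 1, 2 and 4 to 11, from 1); step 3 is a one-step side branch.

**Step 4 (key step).** Most likely to go wrong is poor facial selectivity at C=N: an ortho methoxy oxygen together with the imine nitrogen can hold magnesium in place of the sulfinyl oxygen and so open the chair. Slow addition to the hindered, donor-rich imine is the second concern. The fallback sets the centre by hydride delivery instead of carbon delivery; it sets out from 3 and 7 and returns at 9. Addition of 7 to aldehyde 3 in THF at −78 °C should give the racemic alcohol 1-[4-(benzyloxy)-2,6-dimethoxyphenyl]-5-chloropentan-1-ol F1. Oxidation with 1,1,1-triacetoxy-1,1-dihydro-1,2-benziodoxol-3(1H)-one in CH2Cl2 should give the ketone 1-[4-(benzyloxy)-2,6-dimethoxyphenyl]-5-chloropentan-1-one F2. Condensation with 4 in neat Ti(OEt)4 at 90 °C should give the ketimine (R)-N-{1-[4-(benzyloxy)-2,6-dimethoxyphenyl]-5-chloropentylidene}-2-methylpropane-2-sulfinamide F3. LiBEt3H in THF (−78 → 23 °C) reduces the C=N bond through an open transition state, in which methoxy chelation plays no part, and the nitrogen anion of 8 closes onto the chloride to give 9. The C=N geometry of F3 must be established first, since it decides whether this hydride or a chelating one leads to the (S) centre.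

**Step 8.** Most likely to go wrong is ionization of the C2′–N bond in the strongly acidic medium, with loss of configuration, or alkylation of the activated ring by fragments of the sulfinyl group if its removal before the acylation is incomplete. The fallback builds the pyranone under basic, palladium-catalysed conditions; it sets out from 10 and returns at 15. N-Iodosuccinimide in MeCN at 0 °C iodinates one of the two equivalent positions ortho to the hydroxyl, giving 2-iodo-3,5-dimethoxy-4-[(2S)-1-[(R)-2-methylpropane-2-sulfinyl]piperidin-2-yl]phenol F4. Carbonylative Sonogashira annulation with phenylacetylene under CO (PdCl2(PPh3)2, Et2NH, 90 °C) closes ring C, giving 5,7-dimethoxy-6-[(2S)-1-[(R)-2-methylpropane-2-sulfinyl]piperidin-2-yl]-2-phenyl-4H-chromen-4-one F5. HCl in methanol at 0 °C, followed by NaHCO3 work-up, then removes the sulfinyl group and gives 15.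

**Step 10.** Most likely to go wrong is loss of selectivity between the two phenolic oxygens in the one-flask sequence, or sluggish alkylation of the chelated, doubly flanked 5-hydroxyl. The fallback differentiates the oxygens by acylation with isolation at each stage; it sets out from 17 and returns at 20. Pivaloyl chloride and pyridine at 0 °C acylate only the 7-hydroxyl, giving benzyl (2S)-2-[7-(2,2-dimethylpropanoyloxy)-5-hydroxy-4-oxo-2-phenyl-4H-chromen-6-yl]piperidine-1-carboxylate F6. Dimethyl sulfate and K2CO3 in acetone methylate the remaining hydroxyl, giving benzyl (2S)-2-[7-(2,2-dimethylpropanoyloxy)-5-methoxy-4-oxo-2-phenyl-4H-chromen-6-yl]piperidine-1-carboxylate F7. K2CO3 in methanol removes the ester, giving benzyl (2S)-2-(7-hydroxy-5-methoxy-4-oxo-2-phenyl-4H-chromen-6-yl)piperidine-1-carboxylate F8. The conditions of step 11 then remove the carbamate and methylate nitrogen to give 20.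

**Step 11.** Most likely to go wrong is over-reduction during the exposure that three events in one flask require: hydrogenolysis of the benzylic ring C2′–N bond once nitrogen is basic, or saturation of C2=C3. Formaldehyde may also react at C8, ortho to the freed phenol. The fallback avoids hydrogen altogether; it sets out from 15 and returns at 20. BBr3 as in step 9 gives 16, and allyl chloroformate with NaHCO3 gives prop-2-en-1-yl (2S)-2-(5,7-dihydroxy-4-oxo-2-phenyl-4H-chromen-6-yl)piperidine-1-carboxylate F9. Allyl bromide and K2CO3 in DMF give prop-2-en-1-yl (2S)-2-[5-hydroxy-4-oxo-2-phenyl-7-(prop-2-en-1-yloxy)-4H-chromen-6-yl]piperidine-1-carboxylate F10, and iodomethane in the same flask gives prop-2-en-1-yl (2S)-2-[5-methoxy-4-oxo-2-phenyl-7-(prop-2-en-1-yloxy)-4H-chromen-6-yl]piperidine-1-carboxylate F11. Pd(PPh3)4 (zerovalent palladium) with excess morpholine removes both allyl groups, giving 7-hydroxy-5-methoxy-2-phenyl-6-[(2S)-piperidin-2-yl]-4H-chromen-4-one F12. Formaldehyde and NaBH(OAc)3 then methylate nitrogen to give 20.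

## Further compounds

F1 | step 4 | 1-[4-(benzyloxy)-2,6-dimethoxyphenyl]-5-chloropentan-1-ol (racemic) | OC(CCCCCl)c1c(OC)cc(OCc2ccccc2)cc1OC
F2 | step 4 | 1-[4-(benzyloxy)-2,6-dimethoxyphenyl]-5-chloropentan-1-one | O=C(CCCCCl)c1c(OC)cc(OCc2ccccc2)cc1OC
F3 | step 4 | (R)-N-{1-[4-(benzyloxy)-2,6-dimethoxyphenyl]-5-chloropentylidene}-2-methylpropane-2-sulfinamide (C=N geometry not assigned) | CC(C)(C)[S@@](=O)N=C(CCCCCl)c1c(OC)cc(OCc2ccccc2)cc1OC
F4 | step 8 | 2-iodo-3,5-dimethoxy-4-[(2S)-1-[(R)-2-methylpropane-2-sulfinyl]piperidin-2-yl]phenol | CC(C)(C)[S@@](=O)N1CCCC[C@H]1c1c(OC)cc(O)c(I)c1OC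
F5 | step 8 | 5,7-dimethoxy-6-[(2S)-1-[(R)-2-methylpropane-2-sulfinyl]piperidin-2-yl]-2-phenyl-4H-chromen-4-one | CC(C)(C)[S@@](=O)N1CCCC[C@H]1c1c(OC)cc2oc(-c3ccccc3)cc(=O)c2c1OC
F6 | step 10 | benzyl (2S)-2-[7-(2,2-dimethylpropanoyloxy)-5-hydroxy-4-oxo-2-phenyl-4H-chromen-6-yl]piperidine-1-carboxylate | O=C(OCc1ccccc1)N1CCCC[C@H]1c1c(OC(=O)C(C)(C)C)cc2oc(-c3ccccc3)cc(=O)c2c1O
F7 | step 10 | benzyl (2S)-2-[7-(2,2-dimethylpropanoyloxy)-5-methoxy-4-oxo-2-phenyl-4H-chromen-6-yl]piperidine-1-carboxylate | O=C(OCc1ccccc1)N1CCCC[C@H]1c1c(OC(=O)C(C)(C)C)cc2oc(-c3ccccc3)cc(=O)c2c1OC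
F8 | step 10 | benzyl (2S)-2-(7-hydroxy-5-methoxy-4-oxo-2-phenyl-4H-chromen-6-yl)piperidine-1-carboxylate | O=C(OCc1ccccc1)N1CCCC[C@H]1c1c(O)cc2oc(-c3ccccc3)cc(=O)c2c1OC
F9 | step 11 | prop-2-en-1-yl (2S)-2-(5,7-dihydroxy-4-oxo-2-phenyl-4H-chromen-6-yl)piperidine-1-carboxylate | C=CCOC(=O)N1CCCC[C@H]1c1c(O)cc2oc(-c3ccccc3)cc(=O)c2c1O
F10 | step 11 | prop-2-en-1-yl (2S)-2-[5-hydroxy-4-oxo-2-phenyl-7-(prop-2-en-1-yloxy)-4H-chromen-6-yl]piperidine-1-carboxylate | C=CCOC(=O)N1CCCC[C@H]1c1c(OCC=C)cc2oc(-c3ccccc3)cc(=O)c2c1O
F11 | step 11 | prop-2-en-1-yl (2S)-2-[5-methoxy-4-oxo-2-phenyl-7-(prop-2-en-1-yloxy)-4H-chromen-6-yl]piperidine-1-carboxylate | C=CCOC(=O)N1CCCC[C@H]1c1c(OCC=C)cc2oc(-c3ccccc3)cc(=O)c2c1OC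
F12 | step 11 | 7-hydroxy-5-methoxy-2-phenyl-6-[(2S)-piperidin-2-yl]-4H-chromen-4-one | N1CCCC[C@H]1c1c(O)cc2oc(-c3ccccc3)cc(=O)c2c1OC
A1 | alternative 1 | 7-hydroxy-5-methoxy-4-oxo-2-phenyl-4H-chromene-6-carbaldehyde | COc1c(C=O)c(O)cc2oc(-c3ccccc3)cc(=O)c12
A2 | alternative 1 | (3Z)-4-(trimethylsilyl)but-3-en-1-amine | NCC/C=C\[Si](C)(C)C
A3 | alternative 1 | 7-hydroxy-5-methoxy-2-phenyl-6-[(2S)-1,2,5,6-tetrahydropyridin-2-yl]-4H-chromen-4-one | COc1c([C@@H]2C=CCCN2)c(O)cc2oc(-c3ccccc3)cc(=O)c12
A4 | alternative 2 | 3-[(4-methoxyphenyl)methoxy]cyclobut-2-en-1-one | COc1ccc(COC2=CC(=O)C2)cc1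
A5 | alternative 2 | tert-butyl (2S)-2-({[tri(propan-2-yl)silyl]oxy}ethynyl)piperidine-1-carboxylate | CC(C)[Si](OC#C[C@@H]1CCCCN1C(=O)OC(C)(C)C)(C(C)C)C(C)C
A6 | alternative 2 | tert-butyl (2S)-2-{2-hydroxy-4-[(4-methoxyphenyl)methoxy]-6-[tri(propan-2-yl)silyloxy]phenyl}piperidine-1-carboxylate | CC(C)[Si](Oc1cc(OCc2ccc(OC)cc2)cc(O)c1[C@@H]1CCCCN1C(=O)OC(C)(C)C)(C(C)C)C(C)C
A7 | alternative 3 | 3-{3,5-dimethoxy-4-[(2S)-1-methylpiperidin-2-yl]phenoxy}-3-phenylprop-2-enoic acid | CN1CCCC[C@H]1c1c(OC)cc(OC(=CC(=O)O)c2ccccc2)cc1OC
A8 | alternative 3 | 5,7-dimethoxy-6-[(2S)-1-methylpiperidin-2-yl]-2-phenyl-4H-chromen-4-one | COc1cc2oc(-c3ccccc3)cc(=O)c2c(OC)c1[C@@H]1CCCCN1C
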